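- With a small charge of E I could spend it on one more flask, so I had to choose the J charge: ochre or red, both read at 6.0 min.

common to all: E 0.16 M

| run | J | remark | time |
|---|---|---|---|
| west | 1.3 equiv | run made earlier |  |
| east | 1.2 equiv | run made earlier |  |
| ochre | 1.00 equiv |  | 6.0 min |
| red | 1.50 equiv |  | 6.0 min |

| run | time / min | Z / % | E / % |
|---|---|---|---|
| west | 0.333 | 12.6 | 87.2 |
| west | 0.667 | 22.0 | 78.4 |
| west | 1.33 | 34.3 | 66.0 |
| west | 2.00 | 41.7 | 57.9 |
| west | 4.00 | 53.6 | 46.2 |
| east | 0.833 | 24.4 | 76.2 |
| east | 1.50 | 34.3 | 65.7 |
| east | 2.50 | 43.6 | 56.7 |
| east | 3.00 | 46.7 | 54.1 |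
| east | 4.00 | 50.2 | 48.8 |

(each reading ± 0.3 percentage points)

- the analysis behind the earlier runs scatters by 0.3 percentage points, standard deviation
- a reading or a percentage of Z counts all its forms, free or not

- which of these there is most of at the end, counted by the E in it, ochre (E / Z)
- which of these there is most of at the end, counted by the E in it, red (E / Z)
- the largest of these amounts at the end, in percent of the E charged, ochre
- the largest of these amounts at the end, in percent of the E charged, red

- I took the specific rate s as the rate of Z formation divided by the E still present; if the step is first order in E and in J, s follows free J.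
- In the west run I read s as 0.404 min⁻¹ over the first interval but 0.114 min⁻¹ between 2.00 min and 4.00 min, so it had drifted to 28.1% of its early value.
- Setting that ratio equal to the ratio of free J at the two moments gave n = 2.04, a reading I call the J cost: moles of free J lost per mole of Z formed.
- At that cost I reckoned a ceiling for ochre: the J charged pays for Z up to 49.1%, so I expected ochre to hold more E than Z.
- In red the same reckoning gives 73.7%, so J is the limiting reagent there despite its excess.
- The west run already showed 53.6% Z at 4.00 min, and red has more J and a longer time, so I expected more Z than E in red and chose red.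
- The forecast, reckoned separately from my ceilings, held that “each Z formed appears to tie up a second J”; it gave E as largest in ochre at 53.2%, and Z as largest in red at 66.1%.
- Ochre ended with E largest at 53.2%, and red with Z largest at 66.2%, as forecast. In red, 11.8% of the charged J stood free at the end, while the J cost from the west run, applied to red's final Z, gives 10.1%.

    E + J → X + Z (k = 2.20 M⁻¹ min⁻¹)
    J + X ⇌ Q, settled at all times (K = 16000 M⁻¹)
    D ⇌ Z, rate k3*(cs3 - [Z]) while solid is left; crystals form when [Z] > cs3 (solubility = 0.0890 M, k = 1.70 min⁻¹)

- In a neighbouring flask, red's recipe with 0.900 equiv of J, the J cost gives a reckoned ceiling of 44.2% Z, which points to E as largest. At 6.00 min that flask held 42.5% Z, with E largest and 5.8% of its J free.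

The earlier runs and the new flask were computed from invented constants; noise was put on by code.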